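**Plan**

- Retrosynthesis: the C3–Cl and C3–CH3 bonds and then the C2–Br bond are cut back to a ring B enone. Ring B is then cut at C5–C6 and C1–C2 (Michael addition and aldol condensation with methyl vinyl ketone), and ring A at C6–C11 (bromonium cyclisation of a geranyl unit).
- Forward: geranyl acetate is turned into an enantiopure 6-bromo-7-chloro derivative, ring A closes by solvolytic bromonium cyclisation, and adjustment gives the bromo-β-cyclocitral. Ring B is then spiro-annulated onto C6, and its enone is converted into the trans bromochloride.
- Enabling feature: C6 is the α-carbon of a cyclocitral (ring A, C6–C11). In its dienolate the pseudo-axial C11 methyl is cis to the equatorial C10 bromide, so the two faces of C6 differ and ring B (C1–C6) can be grown on it.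
- Stereochemistry: C10 comes from a Shi epoxidation relayed by stereospecific displacements, and C6 from substrate control in the Michael step. C2 is set by equilibration to the equatorial α-bromo ketone, and C3 by chloride opening a C2/C3 bromonium ion anti to bromine.

Key step: step 7

Remark: spiro compounds carry chamigrene numbering (ring B C1–C5, spiro C6, ring A C7–C11), in which the target is (2R,3R,6R,10S); compounds 5–7 are carried as ring A double-bond isomers that converge on 8, and the Δ2 isomer is the one drawn.

**Route**

Step 1
Reactants: 1 geranyl acetate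
Product: 2 (2E)-5-[(2R)-3,3-dimethyloxiran-2-yl]-3-methylpent-2-en-1-yl acetate ((6R)-6,7-epoxygeranyl acetate)
Conditions: D-fructose-derived Shi ketone (0.3 equiv), KHSO5 (as Oxone, 2KHSO5·KHSO4·K2SO4), K2CO3, Bu4NHSO4, MeCN/CH2(OMe)2/aq. Na2B4O7, 0 °C
Reagents that add atoms: potassium peroxymonosulfate, [K+].[O-]S(=O)(=O)OO
Why: Shi asymmetric epoxidation, in which the chiral dioxirane formed in the flask attacks the electron-rich 6,7-alkene in preference to the 2,3-alkene deactivated by the allylic acetate and, as with other prenyl-type trisubstituted alkenes, should set C6 as R, the source of C10 of the target.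

Step 2
Reactants: 2 (6R)-6,7-epoxygeranyl acetate
Product: 3 (2E,6S)-6-bromo-7-hydroxy-3,7-dimethyloct-2-en-1-yl acetate
Conditions: Li2NiBr4, THF, 0 → 23 °C; aqueous work-up
Reagents that add atoms: dilithium tetrabromonickelate, [Li+].[Li+].[Ni+2].[Br-].[Br-].[Br-].[Br-]
Why: SN2 epoxide opening by soft bromide at the less substituted carbon C6 with inversion, which puts bromine on the secondary carbon in the S configuration and leaves the tertiary hydroxyl as the later leaving group.

Step 3
Reactants: 3 (2E,6S)-6-bromo-7-hydroxy-3,7-dimethyloct-2-en-1-yl acetate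
Product: 4 (2E,6S)-6-bromo-7-chloro-3,7-dimethyloct-2-en-1-yl acetate
Conditions: SOCl2, CH2Cl2, 0 °C
Reagents that add atoms: thionyl chloride, ClS(Cl)=O
Why: deoxychlorination of a tertiary alcohol through its chlorosulfite with neighbouring-group participation, in which the anti bromine expels the leaving group and chloride reopens the bromonium ion at the tertiary carbon, so that C6 is not touched.

Step 4
Reactants: 4 (2E,6S)-6-bromo-7-chloro-3,7-dimethyloct-2-en-1-yl acetate
Product: 5 [(5S)-5-bromo-2,6,6-trimethylcyclohex-2-en-1-yl]methyl acetate (Δ2 isomer drawn; Δ1 and exocyclic isomers accompany it)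
Conditions: (CF3)2CHOH (0.02 M), NaHCO3 (solid), 23 °C
Reagents that add atoms: none
Why: bromonium-initiated cation–olefin cyclisation, in which solvolysis of the tertiary chloride in the ionising, non-nucleophilic alcohol regenerates the bromonium ion with bromine still on C6, the 2,3-alkene attacks C7 through a chair transition state to close ring A (the later C6–C11 bond) with bromine equatorial, and proton loss ends the process; transfer of bromonium between alkenes, the racemising pathway, is disfavoured by the solvent and the dilution.

Step 5
Reactants: 5 [(5S)-5-bromo-2,6,6-trimethylcyclohex-2-en-1-yl]methyl acetate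
Product: 6 [(5S)-5-bromo-2,6,6-trimethylcyclohex-2-en-1-yl]methanol (with its double-bond isomers)
Conditions: K2CO3 (0.2 equiv), MeOH, 0 °C
Reagents that add atoms: none
Why: base-catalysed transesterification of the acetate under conditions too mild to substitute or eliminate the equatorial neopentyl bromide.

Step 6
Reactants: 6 [(5S)-5-bromo-2,6,6-trimethylcyclohex-2-en-1-yl]methanol
Product: 8 (5S)-5-bromo-2,6,6-trimethylcyclohex-1-ene-1-carbaldehyde, via bromo-α-cyclocitral 7 (not isolated)
Conditions: Dess–Martin periodinane, CH2Cl2, 23 °C; then DBU (3 equiv), 23 °C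
Reagents that add atoms: none
Why: Dess–Martin oxidation gives the aldehydes without acid or strong base, and amidine-catalysed isomerisation through the dienol(ate) should then funnel every double-bond isomer into the tetrasubstituted conjugated enal, the thermodynamic isomer.

Step 7
Reactants: 8 (5S)-5-bromo-2,6,6-trimethylcyclohex-1-ene-1-carbaldehyde; 9 methyl vinyl ketone (but-3-en-2-one)
Product: 12 (6R,10S)-10-bromo-7,11,11-trimethylspiro[5.5]undeca-1,7-dien-3-one, via keto aldehyde 10 (not isolated), via spiro ketol 11 (not isolated)
Conditions: KOt-Bu (0.3 equiv), t-BuOH/THF, 0 °C, slow addition of 9 (2 equiv); then KOH (0.5 equiv), MeOH, 40 °C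
Reagents that add atoms: none
Why: Alkoxide removes H8 to give the extended dienolate, which adds through its α-carbon C6 to 9 (C5–C6 bond) and thereby moves the ring A alkene to C7=C8; the methyl ketone of 10 then attacks the now non-enolisable aldehyde (C1–C2 bond) and 11 dehydrates by E1cB. The closest known reaction type is the Robinson annulation in its spiroannulating form with α,α-disubstituted aldehydes, joined to the deconjugative α-alkylation of cyclocitral dienolates. Ring B closes by a 6-(enolendo)-exo-trig aldol addition. The new stereocentre C6 is set by the substrate: in the half-chair dienolate with the C10 bromide equatorial, C5 bonds pseudo-axially on the face anti to the pseudo-axial C11 methyl, which is cis to bromine, so C5 ends trans and C1 cis to bromine, while the other axial approach would need an axial bromine syn to the incoming chain. The step needs α- over γ-attack, which metal dienolates favour and which is reinforced because only the α-adduct can enter the irreversible aldol condensation that drains the reversible Michael equilibrium. The bromide should survive because it is secondary, neopentyl and equatorial, so it has no anti-periplanar hydrogen for elimination and lies in the nodal plane of the dienolate, unaligned for 1,3-displacement.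

Step 8
Reactants: 12 (6R,10S)-10-bromo-7,11,11-trimethylspiro[5.5]undeca-1,7-dien-3-one
Product: 13 {[(6R,10S)-10-bromo-7,11,11-trimethylspiro[5.5]undeca-2,7-dien-3-yl]oxy}triethylsilane
Conditions: RhCl(PPh3)3 (2 mol %), Et3SiH, THF, 50 °C
Reagents that add atoms: triethylsilane, CC[SiH](CC)CC
Why: rhodium-catalysed 1,4-hydrosilylation of the enone (monohydrosilanes add in the conjugate sense), which fixes the enol ether at C2=C3 and leaves the hindered trisubstituted ring A alkene and the alkyl bromide alone.

Step 9
Reactants: 13 {[(6R,10S)-10-bromo-7,11,11-trimethylspiro[5.5]undeca-2,7-dien-3-yl]oxy}triethylsilane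
Product: 14 (2R,6R,10S)-2,10-dibromo-7,11,11-trimethylspiro[5.5]undec-7-en-3-one
Conditions: NBS, THF, −78 → 0 °C; then LiBr, DMF, 23 °C
Reagents that add atoms: N-bromosuccinimide, BrN1C(=O)CCC1=O; lithium bromide, [Li+].[Br-] (degenerate bromide exchange at C2)
Why: electrophilic α-bromination of a silyl enol ether, regiospecific for C2, followed by Finkelstein-type bromide exchange that epimerises C2 to the thermodynamic equatorial bromide, which is cis to C11 because ring B keeps C11 equatorial and C7 axial and an axial C2 bromine would be syn-axial to C7.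

Step 10
Reactants: 14 (2R,6R,10S)-2,10-dibromo-7,11,11-trimethylspiro[5.5]undec-7-en-3-one
Product: 15 (2R,3S,6R,10S)-2,10-dibromo-3,7,11,11-tetramethylspiro[5.5]undec-7-en-3-ol (hydroxyl cis to the C2 bromine; the 3R epimer may accompany it)
Conditions: MeMgBr, CeCl3 (anhydrous), THF, −78 °C; then H2O, −78 °C
Reagents that add atoms: methylmagnesium bromide, C[Mg]Br
Why: cerium-mediated Grignard 1,2-addition, which suppresses enolisation and halogen–metal exchange of the α-bromo ketone; methyl is expected to enter anti to the C2 bromine by equatorial attack, and the C3 configuration is not critical because step 11 forms this centre anew.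

Step 11
Reactants: 15 (2R,3S,6R,10S)-2,10-dibromo-3,7,11,11-tetramethylspiro[5.5]undec-7-en-3-ol
Product: 16 (2R,3R,6R,10S)-2,10-dibromo-3-chloro-3,7,11,11-tetramethylspiro[5.5]undec-7-ene (CNP0126187.3)
Conditions: TiCl4 (1.5 equiv), 2,6-di-tert-butylpyridine (1.2 equiv), CH2Cl2, −78 → −40 °C; cold aqueous quench
Reagents that add atoms: titanium tetrachloride, Cl[Ti](Cl)(Cl)Cl
Why: Lewis-acid-mediated SN1 chlorination of a tertiary alcohol with neighbouring-group participation, in which ionisation of the titanium alkoxide gives a C3 cation bridged by the C2 bromine on the face that bromine occupies and chloride opens this bromonium ion at the more substituted carbon anti to bromine, so that either C3 epimer of 15 should give the trans bromochloride with chlorine equatorial and methyl axial, while the hindered pyridine traps HCl and shields the ring A alkene from protonation.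

**Compound list**

1 | geranyl acetate | CC(C)=CCC/C(C)=C/COC(C)=O | starting material
2 | (2E)-5-[(2R)-3,3-dimethyloxiran-2-yl]-3-methylpent-2-en-1-yl acetate | CC(=O)OC/C=C(\C)CC[C@H]1OC1(C)C | intermediate
3 | (2E,6S)-6-bromo-7-hydroxy-3,7-dimethyloct-2-en-1-yl acetate | CC(=O)OC/C=C(\C)CC[C@H](Br)C(C)(C)O | intermediate
4 | (2E,6S)-6-bromo-7-chloro-3,7-dimethyloct-2-en-1-yl acetate | CC(=O)OC/C=C(\C)CC[C@H](Br)C(C)(C)Cl | intermediate
5 | [(5S)-5-bromo-2,6,6-trimethylcyclohex-2-en-1-yl]methyl acetate (Δ2 isomer of the double-bond isomer mixture) | CC(=O)OCC1C(C)=CC[C@H](Br)C1(C)C | intermediate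
6 | [(5S)-5-bromo-2,6,6-trimethylcyclohex-2-en-1-yl]methanol (Δ2 isomer of the mixture) | OCC1C(C)=CC[C@H](Br)C1(C)C | intermediate
7 | (5S)-5-bromo-2,6,6-trimethylcyclohex-2-ene-1-carbaldehyde (bromo-α-cyclocitral, not isolated) | O=CC1C(C)=CC[C@H](Br)C1(C)C | intermediate
8 | (5S)-5-bromo-2,6,6-trimethylcyclohex-1-ene-1-carbaldehyde | CC=1CC[C@H](Br)C(C)(C)C=1C=O | intermediate
9 | methyl vinyl ketone | CC(=O)C=C | starting material
10 | (1R,5S)-5-bromo-2,6,6-trimethyl-1-(3-oxobutyl)cyclohex-2-ene-1-carbaldehyde (not isolated) | CC1=CC[C@H](Br)C(C)(C)[C@]1(CCC(C)=O)C=O | intermediate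
11 | (6R,10S)-10-bromo-1-hydroxy-7,11,11-trimethylspiro[5.5]undec-7-en-3-one (C1 epimers, not isolated) | CC1=CC[C@H](Br)C(C)(C)[C@@]12CCC(=O)CC2O | intermediate
12 | (6R,10S)-10-bromo-7,11,11-trimethylspiro[5.5]undeca-1,7-dien-3-one | CC1=CC[C@H](Br)C(C)(C)[C@@]12CCC(=O)C=C2 | intermediate
13 | {[(6R,10S)-10-bromo-7,11,11-trimethylspiro[5.5]undeca-2,7-dien-3-yl]oxy}triethylsilane | CC1=CC[C@H](Br)C(C)(C)[C@@]12CCC(O[Si](CC)(CC)CC)=CC2 | intermediate
14 | (2R,6R,10S)-2,10-dibromo-7,11,11-trimethylspiro[5.5]undec-7-en-3-one | CC1=CC[C@H](Br)C(C)(C)[C@@]12CCC(=O)[C@H](Br)C2 | intermediate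
15 | (2R,3S,6R,10S)-2,10-dibromo-3,7,11,11-tetramethylspiro[5.5]undec-7-en-3-ol | CC1=CC[C@H](Br)C(C)(C)[C@@]12CC[C@](C)(O)[C@H](Br)C2 | intermediate
16 | (2R,3R,6R,10S)-2,10-dibromo-3-chloro-3,7,11,11-tetramethylspiro[5.5]undec-7-ene | CC1=CC[C@H](Br)C(C)(C)[C@@]12CC[C@@](C)(Cl)[C@H](Br)C2 | target

**Step count and risks**

Total steps: 11. Longest linear sequence: 11 steps (1 → 16); 9 enters at step 7.

Steps most likely to fail:

Step 7. Bond formation at C6 may be slowed by the adjacent quaternary C11, so that addition through the γ-carbon C8, reversal of the Michael addition or base-induced polymerisation of 9 take over. The fallback makes the C5–C6 bond by alkylation and sets out from 8. KN(SiMe3)2 in THF/DMPU at −78 °C followed by 2-(2-iodoethyl)-2-methyl-1,3-dioxolane should give, by deconjugative α-alkylation on the same face of the dienolate, (1R,5S)-5-bromo-2,6,6-trimethyl-1-[2-(2-methyl-1,3-dioxolan-2-yl)ethyl]cyclohex-2-ene-1-carbaldehyde F1. Aqueous HCl in THF removes the dioxolane and returns to the route at 10, which KOH in MeOH closes to 12.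

Step 11. Facial control may be lost if chloride captures the cation before bromine bridges (chlorine entering cis to bromine), and proton loss to alkenes or opening of the bromonium ion at C2 with a 1,2-shift of bromine may compete. The fallback adds bromine and chlorine together to a C2=C3 alkene and sets out from 13, replacing steps 9–11. MeLi in THF at 0 °C frees the lithium enolate, and PhNTf2 traps it as (6R,10S)-10-bromo-7,11,11-trimethylspiro[5.5]undeca-2,7-dien-3-yl trifluoromethanesulfonate F2. Negishi coupling with MeZnCl and Pd(PPh3)4 in THF gives (6R,10S)-10-bromo-3,7,11,11-tetramethylspiro[5.5]undeca-2,7-diene F3 (10-bromo-α-chamigrene). Bromochlorination with Bu4NBrCl2 in CH2Cl2 at −78 °C returns to the route at 16. It relies on bromonium formation on the ring B alkene face anti to the pseudo-axial C7, anti addition with chloride at the tertiary carbon, and the ring A alkene being the more hindered one; the facial preference is not secured.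

Step 4. The acetate-deactivated 2,3-alkene may capture the bromonium ion too slowly, so that chloride return, elimination to acyclic products or bromonium transfer between alkenes (erosion of enantiopurity) compete. The fallback makes ring A racemic and resolves it, setting out from 1. Direct bromonium cyclisation with 2,4,4,6-tetrabromocyclohexa-2,5-dienone in MeNO2 gives racemic (5-bromo-2,6,6-trimethylcyclohex-2-en-1-yl)methyl acetate F4 with its double-bond isomers. The conditions of step 5 give racemic (5-bromo-2,6,6-trimethylcyclohex-2-en-1-yl)methanol F5, and those of step 6 give racemic 5-bromo-2,6,6-trimethylcyclohex-1-ene-1-carbaldehyde F6. Preparative chromatography on a chiral stationary phase separates the S enantiomer, which returns to the route at 8.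

**Further compounds**

F1 | step 7 | (1R,5S)-5-bromo-2,6,6-trimethyl-1-[2-(2-methyl-1,3-dioxolan-2-yl)ethyl]cyclohex-2-ene-1-carbaldehyde | CC1=CC[C@H](Br)C(C)(C)[C@]1(CCC2(C)OCCO2)C=O
F2 | step 11 | (6R,10S)-10-bromo-7,11,11-trimethylspiro[5.5]undeca-2,7-dien-3-yl trifluoromethanesulfonate | CC1=CC[C@H](Br)C(C)(C)[C@@]12CCC(OS(=O)(=O)C(F)(F)F)=CC2
F3 | step 11 | (6R,10S)-10-bromo-3,7,11,11-tetramethylspiro[5.5]undeca-2,7-diene | CC1=CC[C@H](Br)C(C)(C)[C@@]12CCC(C)=CC2
F4 | step 4 | racemic (5-bromo-2,6,6-trimethylcyclohex-2-en-1-yl)methyl acetate | CC(=O)OCC1C(C)=CCC(Br)C1(C)C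
F5 | step 4 | racemic (5-bromo-2,6,6-trimethylcyclohex-2-en-1-yl)methanol | OCC1C(C)=CCC(Br)C1(C)C
F6 | step 4 | racemic 5-bromo-2,6,6-trimethylcyclohex-1-ene-1-carbaldehyde | CC1=C(C=O)C(C)(C)C(Br)CC1
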